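The route rests on disconnecting the C13–C14 bond of the six-membered ring (C1, C10–C14): its cis-vicinal diacetate next to the quaternary C1 is read as a pinacol. A samarium diiodide pinacol cyclisation of a 13,14-dialdehyde closes this last carbocycle on the finished ten-membered ring/γ-lactone and sets C13 and C14 in one operation, the axial C15 methyl on C1 steering both. The precursor is the bicyclic lactone carrying a neopentyl aldehyde on C1 and a 4-oxobut-1-en-2-yl arm on C10. C1/C10 come from a dianionic Ireland–Claisen rearrangement, the lactone from a samarium Reformatsky closure, and the ten-membered ring from a palladium-mediated diene coupling.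

Key step: step 28

Remark on the chemistry: the 11,20-oxirane is treated as a functional group and is made by epoxidation of the 11(20)-alkene once the carbon skeleton is complete.

Locants C1–C20 are those of the target: ten-membered ring C1–C10; six-membered ring C1, C10–C14; C15 methyl on C1; C16 CH2O on C5; C17, C18, C19 lactone CH, its methyl and its carbonyl; C20 exocyclic carbon on C11. "As in the target" means the same spatial arrangement as in the target SMILES. TBS = tert-butyldimethylsilyl, TBDPS = tert-butyldiphenylsilyl, PMB = 4-methoxybenzyl.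

Step 1
Reactants: 1 (R)-4-benzyl-3-propanoyl-1,3-oxazolidin-2-one; 2 3-(trimethylsilyl)prop-2-ynal
Product: 3 syn-aldol imide (2R,3R)
Conditions: Bu2BOTf, Et3N, CH2Cl2, −78 to 0 °C; then pH 7 buffer, MeOH, H2O2
Reagents that add atoms: none
Why: Evans syn-aldol reaction, in which the Z-boron enolate reacts through a Zimmerman–Traxler chair on the face opposite the benzyl group and so sets the carbinol centre that becomes C2 (the α-methyl centre is erased later by enolisation).

Step 2
Reactants: 3 syn-aldol imide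
Product: 4 (Z)-vinylsilane imide
Conditions: H2 (1 atm), Pd/CaCO3 poisoned with Pb(OAc)2, quinoline, EtOAc, rt
Reagents that add atoms: none
Why: Lindlar semihydrogenation adds hydrogen syn to the silylalkyne and should stop at the (Z)-vinylsilane, a base- and hydride-stable precursor of the (3Z)-iodide and a bulky directing group for step 8.

Step 3
Reactants: 4 (Z)-vinylsilane imide
Product: 5 (2R,3R,4Z)-3-hydroxy-2-methyl-5-(trimethylsilyl)pent-4-enoic acid
Conditions: LiOH, H2O2, THF/H2O, 0 °C; then Na2SO3; aq. HCl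
Reagents that add atoms: hydrogen peroxide, OO
Why: Evans auxiliary cleavage, the hydroperoxide anion attacking the exocyclic imide carbonyl selectively, leaves both stereocentres untouched.

Step 4
Reactants: 6 triethyl phosphonoacetate; 7 tert-butyl(2-iodoethoxy)dimethylsilane
Product: 8 ethyl 4-(TBS-oxy)-2-(diethoxyphosphoryl)butanoate
Conditions: NaH, DMF, 0 to 60 °C
Reagents that add atoms: none
Why: SN2 C-alkylation of the sodium phosphonoacetate anion by the primary iodide brings in the C12–C13 arm in protected form.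

Step 5
Reactants: 8 phosphonate; 9 2-[(4-methoxybenzyl)oxy]acetaldehyde
Product: 10 (E)-enoate
Conditions: NaH, THF, 0 °C to rt
Reagents that add atoms: none
Why: Horner–Wadsworth–Emmons olefination should give mainly the (E)-enoate with C9 trans to the ester carbon (C20), the alkene geometry that step 8 translates into the C10 configuration.

Step 6
Reactants: 10 (E)-enoate
Product: 11 (E)-allylic alcohol
Conditions: (i-Bu)2AlH, CH2Cl2, −78 °C; aq. potassium sodium tartrate (KNaC4H4O6)
Reagents that add atoms: none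
Why: 1,2-reduction of the conjugated ester by the aluminium hydride gives the allylic alcohol without changing the alkene geometry or the silyl and PMB ethers.

Step 7
Reactants: 5 acid; 11 (E)-allylic alcohol
Product: 12 allylic ester
Conditions: EDC·HCl, DMAP (cat.), CH2Cl2, 0 °C to rt
Reagents that add atoms: none
Why: carbodiimide (Steglich-type) esterification acylates the unhindered primary allylic alcohol much faster than the hindered secondary hydroxyl of 5.

Step 8
Reactants: 12 allylic ester
Product: 14 Claisen acid, via chelated dilithium alkoxide enolate 13 (not isolated)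
Conditions: LiN(i-Pr)2 (2.3 equiv), THF, −78 °C to rt, then 40 °C; aq. HCl
Reagents that add atoms: none
Why: dianionic Ireland–Claisen rearrangement, in which the lithium alkoxide at C2 chelates the ester enolate (fixed enolate geometry, C2–O in the enolate plane) and the allyl unit is delivered through a chair transition state to the face opposite the C2 vinylsilane branch (Fráter–Seebach sense) with C9 equatorial as dictated by the (E)-alkene, which sets the quaternary C1 and C10 together and creates the 11(20)-methylene.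

Step 9
Reactants: 14 Claisen acid
Product: 15 2,14-diol
Conditions: LiAlH4, THF, 0 °C to rt
Reagents that add atoms: none
Why: hydride reduction of the α-quaternary carboxylic acid gives the neopentyl C14 alcohol, the vinylsilane, alkene and ethers being inert.

Step 10
Reactants: 15 2,14-diol
Product: 16 14-O-TBS ether
Conditions: TBSCl, imidazole, DMF, 0 °C
Reagents that add atoms: tert-butyldimethylsilyl chloride, CC(C)(C)[Si](C)(C)Cl
Why: silyl ether formation is selective for the primary C14 hydroxyl over the hindered secondary allylic C2 hydroxyl.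

Step 11
Reactants: 16 14-O-TBS ether
Product: 17 2-O-acetate
Conditions: Ac2O, pyridine, DMAP (cat.), CH2Cl2, rt
Reagents that add atoms: acetic anhydride, CC(=O)OC(C)=O
Why: DMAP-catalysed acylation installs the C2 acetate of the target.

Step 12
Reactants: 17 2-O-acetate
Product: 18 C9 alcohol
Conditions: DDQ, CH2Cl2/pH 7 buffer, 0 °C
Reagents that add atoms: none
Why: oxidative PMB ether cleavage (hydride abstraction to the oxocarbenium ion, then hydrolysis) frees the C9 alcohol while silyl ethers, acetate and vinylsilane survive.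

Step 13
Reactants: 18 C9 alcohol
Product: 19 (3Z)-vinyl iodide
Conditions: N-iodosuccinimide, (CF3)2CHOH, 0 °C
Reagents that add atoms: N-iodosuccinimide, O=C1CCC(=O)N1I
Why: ipso-iododesilylation of the vinylsilane (β-silyl cation, loss of silicon) proceeds with retention to the (3Z)-vinyl iodide, and is placed here because no anisyl ring or tertiary hydroxyl that could compete for the iodonium source is present.

Step 14
Reactants: 19 (3Z)-vinyl iodide
Product: 20 C9 aldehyde
Conditions: Dess–Martin periodinane, NaHCO3, CH2Cl2, 0 °C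
Reagents that add atoms: none
Why: Dess–Martin oxidation under buffered, non-basic conditions gives the α-branched aldehyde without epimerisation at C10 or migration of the 11(20)-alkene into conjugation.

Step 15
Reactants: 21 2-chloro-N-methoxy-N-methylacetamide; 22 (4-methoxyphenyl)methanol
Product: 23 N-methoxy-2-[(4-methoxybenzyl)oxy]-N-methylacetamide
Conditions: NaH, THF, 0 °C to rt
Reagents that add atoms: none
Why: Williamson ether synthesis, the alkoxide displacing the activated α-chloride.

Step 16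
Reactants: 23 Weinreb amide; 24 tert-butyldiphenyl(prop-2-yn-1-yloxy)silane
Product: 25 ynone
Conditions: n-BuLi, THF, −78 °C (24, then 23); aq. NH4Cl
Reagents that add atoms: none
Why: addition of the lithiated alkyne to the Weinreb amide stops at the chelated tetrahedral adduct, which collapses to the ynone only on work-up.

Step 17
Reactants: 25 ynone
Product: 26 (Z)-β-iodoenone
Conditions: NaI, AcOH, rt
Reagents that add atoms: sodium iodide, [Na+].[I-]
Why: conjugate hydroiodination of the ynone, iodide adding to the β-carbon and the proton arriving anti, gives the (Z)-β-iodoenone with iodine cis to the carbonyl carbon (C7), which fixes the later C5=C6 geometry.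

Step 18
Reactants: 20 C9 aldehyde; 26 (Z)-β-iodoenone
Product: 27 aldol adduct
Conditions: Bu2BOTf, i-Pr2NEt, CH2Cl2, −78 °C; then 20, −78 to −20 °C; pH 7 buffer, MeOH, H2O2
Reagents that add atoms: none
Why: boron aldol reaction, in which Bu2BOTf enolises 26 only at C8 to the Z-enolate, whose Zimmerman–Traxler chair gives the 8,9-syn adduct and, because the Felkin mode would force a syn-pentane contact between the C8 alkoxy group and the C11 branch of the aldehyde, should add to the anti-Felkin face, which sets C9 as in the target (C8 is a temporary centre).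

Step 19
Reactants: 27 aldol adduct
Product: 28 9-O-acetate
Conditions: Ac2O, pyridine, DMAP (cat.), CH2Cl2, 0 °C
Reagents that add atoms: acetic anhydride, CC(=O)OC(C)=O
Why: acylation installs the C9 acetate of the target at once, so that only the C7 and C8 oxygens remain to be told apart.

Step 20
Reactants: 28 9-O-acetate
Product: 29 C7 alcohol
Conditions: Zn(BH4)2, Et2O, −30 °C
Reagents that add atoms: none
Why: chelation-controlled (Cram chelate) 1,2-reduction, zinc bridging the ketone and the C8 PMB ether so that hydride enters opposite the C9 branch, should give the 7,8-anti alcohol, which is C7 as in the target.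

Step 21
Reactants: 29 C7 alcohol; 30 2-bromopropanoyl bromide
Product: 31 7-O-(2-bromopropanoyl) ester
Conditions: pyridine, CH2Cl2, −20 °C
Reagents that add atoms: none
Why: nucleophilic acyl substitution on the acid bromide esterifies the only free hydroxyl (C7) and brings in C17–C19 (the bromine-bearing centre need not be controlled).

Step 22
Reactants: 31 bromopropanoyl ester
Product: 32 C8 alcohol
Conditions: DDQ, CH2Cl2/pH 7 buffer, 0 °C
Reagents that add atoms: none
Why: oxidative PMB cleavage unveils the temporary C8 hydroxyl, the vinyl iodides, bromoester, acetates and silyl ethers being inert to DDQ.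

Step 23
Reactants: 32 C8 alcohol
Product: 33 C8 ketone
Conditions: Dess–Martin periodinane, NaHCO3, CH2Cl2, 0 °C
Reagents that add atoms: none
Why: Dess–Martin oxidation turns the temporary C8 carbinol into the ketone and thereby removes this stereocentre.

Step 24
Reactants: 33 C8 ketone
Product: 34 hydroxy lactone
Conditions: SmI2 (2.2 equiv), THF, −78 °C
Reagents that add atoms: none
Why: intramolecular samarium Reformatsky reaction, in which SmI2 reduces the carbon–bromine bond and the samarium enolate adds to the C8 ketone through a five-membered chelated transition state that keeps the C6 and C9 branches trans across C7–C8 and the C18 methyl trans to C9, which closes the γ-lactone and sets C8 and C17 (C17, being α to the lactone carbonyl, can also be equilibrated to this more stable arrangement).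

Step 25
Reactants: 34 hydroxy lactone
Product: 36 ten-membered carbocycle, via C4 trimethylstannane 35 (not isolated)
Conditions: Pd(PPh3)4 (10 mol%), Me3SnSnMe3 (1.05 equiv), 1,4-dioxane, 90 °C, 2 mM
Reagents that add atoms: none
Why: Stille–Kelly coupling, in which zerovalent palladium stannylates one vinyl iodide with the distannane and the vinylstannane then couples intramolecularly with the second iodide with retention at both alkenes, should forge the C4–C5 bond and close the ten-membered ring as its (3Z,5E)-diene.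

Step 26
Reactants: 36 ten-membered carbocycle
Product: 37 13,14-diol
Conditions: HF·pyridine, pyridine, THF, 0 °C to rt
Reagents that add atoms: none
Why: buffered HF desilylation removes the two primary TBS ethers far faster than the TBDPS ether at C16.

Step 27
Reactants: 37 13,14-diol
Product: 38 13,14-dialdehyde
Conditions: Dess–Martin periodinane, NaHCO3, CH2Cl2, 0 °C; used at once
Reagents that add atoms: none
Why: double Dess–Martin oxidation of the two primary alcohols gives the dialdehyde under non-basic conditions that leave the tertiary C8 hydroxyl alone and keep the β,γ-unsaturated C13 aldehyde unconjugated.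

Step 28
Reactants: 38 13,14-dialdehyde
Product: 39 13,14-cis-diol with the six-membered ring closed
Conditions: SmI2 (2.5 equiv), t-BuOH (2 equiv), THF, −78 to −20 °C, 2 mM, slow addition of 38
Reagents that add atoms: none
Why: SmI2 transfers an electron to the aldehydes (the unhindered C13 aldehyde first) and the ketyl adds to the second samarium-bound carbonyl (or two ketyls couple), the closest known reaction type being the samarium diiodide pinacol cyclisation of 1,6-dialdehydes to cis-cyclohexane-1,2-diols. The six-membered ring C1, C10–C14 is closed by the C13–C14 bond in a 6-exo-trig ketyl-to-carbonyl addition on the ten-membered template. Both oxygens are bound to one trivalent samarium centre in the transition state, so the new diol should be cis (C13 relative to C14). In the chair-like transition state fixed by the trans-disposed C1–C2 and C10–C9 ring bonds the C15 methyl on C1 is axial, so the C14–O bond goes axial anti to it and the C13–O bond equatorial, away from a 1,3-diaxial contact with C15, which gives both new centres as in the target (both oxygens α). The step needs chemoselectivity for the two aldehydes over lactone, allylic acetates and diene (SmI2 without HMPA at low temperature should leave them) and intramolecular over intermolecular coupling (high dilution, slow addition), and the labile C13 aldehyde is used directly after step 27.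

Step 29
Reactants: 39 13,14-cis-diol
Product: 40 2,9,13,14-tetraacetate
Conditions: Ac2O, pyridine, DMAP (cat.), CH2Cl2, rt
Reagents that add atoms: acetic anhydride, CC(=O)OC(C)=O
Why: acylation of the two secondary hydroxyls completes the tetraacetate, the hindered tertiary C8 hydroxyl staying free under these mild conditions.

Step 30
Reactants: 40 tetraacetate
Product: 41 16-O-TBDPS ether of the target
Conditions: dimethyldioxirane, acetone, −20 to 0 °C
Reagents that add atoms: dimethyldioxirane, CC1(C)OO1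
Why: electrophilic epoxidation should pick the electron-rich exocyclic 11(20)-alkene over the diene, which is deactivated by three allylic oxygens and shielded by the silyl ether, and attack the α-face because the β-face is blocked by the axial C15 methyl, which sets C11 (R).

Step 31
Reactants: 41 16-O-TBDPS ether of the target
Product: 42 CNP0317528.1
Conditions: TBAF, AcOH (1:1), THF, 0 °C to rt
Reagents that add atoms: none
Why: buffered fluoride cleaves the silicon–oxygen bond at C16 without opening the epoxide or moving the acetates.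

Compound list

1 | (R)-4-benzyl-3-propanoyl-1,3-oxazolidin-2-one | CCC(=O)N1[C@H](Cc2ccccc2)COC1=O | starting material
2 | 3-(trimethylsilyl)prop-2-ynal | C[Si](C)(C)C#CC=O | starting material
3 | (R)-4-benzyl-3-[(2R,3R)-3-hydroxy-2-methyl-5-(trimethylsilyl)pent-4-ynoyl]-1,3-oxazolidin-2-one | C[Si](C)(C)C#C[C@H](O)[C@@H](C)C(=O)N1[C@H](Cc2ccccc2)COC1=O | intermediate
4 | (R)-4-benzyl-3-[(2R,3R,4Z)-3-hydroxy-2-methyl-5-(trimethylsilyl)pent-4-enoyl]-1,3-oxazolidin-2-one | C[Si](C)(C)/C=C\[C@H](O)[C@@H](C)C(=O)N1[C@H](Cc2ccccc2)COC1=O | intermediate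
5 | (2R,3R,4Z)-3-hydroxy-2-methyl-5-(trimethylsilyl)pent-4-enoic acid | C[Si](C)(C)/C=C\[C@H](O)[C@@H](C)C(O)=O | intermediate
6 | triethyl phosphonoacetate | CCOC(=O)CP(=O)(OCC)OCC | starting material
7 | tert-butyl(2-iodoethoxy)dimethylsilane | CC(C)(C)[Si](C)(C)OCCI | starting material
8 | ethyl 4-[(tert-butyldimethylsilyl)oxy]-2-(diethoxyphosphoryl)butanoate (racemic) | CCOC(=O)C(CCO[Si](C)(C)C(C)(C)C)P(=O)(OCC)OCC | intermediate
9 | 2-[(4-methoxybenzyl)oxy]acetaldehyde | COc1ccc(COCC=O)cc1 | starting material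
10 | ethyl (E)-2-{2-[(tert-butyldimethylsilyl)oxy]ethyl}-4-[(4-methoxybenzyl)oxy]but-2-enoate | CCOC(=O)/C(CCO[Si](C)(C)C(C)(C)C)=C/COCc1ccc(OC)cc1 | intermediate
11 | (E)-2-{2-[(tert-butyldimethylsilyl)oxy]ethyl}-4-[(4-methoxybenzyl)oxy]but-2-en-1-ol | OC/C(CCO[Si](C)(C)C(C)(C)C)=C/COCc1ccc(OC)cc1 | intermediate
12 | allylic ester of acid 5 with alcohol 11 | C[Si](C)(C)/C=C\[C@H](O)[C@@H](C)C(=O)OC/C(CCO[Si](C)(C)C(C)(C)C)=C/COCc1ccc(OC)cc1 | intermediate
13 | chelated dilithium alkoxide enolate of 12 (enolate oxygen cis to the carbinol carbon) | [Li+].[Li+].C[Si](C)(C)/C=C\[C@H]([O-])/C(C)=C(\[O-])OC/C(CCO[Si](C)(C)C(C)(C)C)=C/COCc1ccc(OC)cc1 | intermediate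
14 | Claisen acid: C14 acid on quaternary C1 (C15 methyl); C1 also bears C2H(OH)–CH=CH–SiMe3 (3Z) and C10H(CH2OPMB)–C(=CH2)–CH2CH2OTBS; C1, C2, C10 as in the target | C[Si](C)(C)/C=C\[C@H](O)[C@@](C)(C(O)=O)[C@@H](COCc1ccc(OC)cc1)C(=C)CCO[Si](C)(C)C(C)(C)C | intermediate
15 | 2,14-diol: 14 with CH2OH in place of CO2H | C[Si](C)(C)/C=C\[C@H](O)[C@@](C)(CO)[C@@H](COCc1ccc(OC)cc1)C(=C)CCO[Si](C)(C)C(C)(C)C | intermediate
16 | 14-O-TBS ether of 15 (2-OH free) | C[Si](C)(C)/C=C\[C@H](O)[C@@](C)(CO[Si](C)(C)C(C)(C)C)[C@@H](COCc1ccc(OC)cc1)C(=C)CCO[Si](C)(C)C(C)(C)C | intermediate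
17 | 2-O-acetate of 16 (9-O-PMB, 13,14-di-O-TBS, C4 SiMe3) | C[Si](C)(C)/C=C\[C@H](OC(C)=O)[C@@](C)(CO[Si](C)(C)C(C)(C)C)[C@@H](COCc1ccc(OC)cc1)C(=C)CCO[Si](C)(C)C(C)(C)C | intermediate
18 | C9 alcohol: 17 without the PMB group | C[Si](C)(C)/C=C\[C@H](OC(C)=O)[C@@](C)(CO[Si](C)(C)C(C)(C)C)[C@@H](CO)C(=C)CCO[Si](C)(C)C(C)(C)C | intermediate
19 | (3Z)-vinyl iodide: 18 with iodine in place of SiMe3 at C4 | I/C=C\[C@H](OC(C)=O)[C@@](C)(CO[Si](C)(C)C(C)(C)C)[C@@H](CO)C(=C)CCO[Si](C)(C)C(C)(C)C | intermediate
20 | C9 aldehyde of 19 | I/C=C\[C@H](OC(C)=O)[C@@](C)(CO[Si](C)(C)C(C)(C)C)[C@@H](C=O)C(=C)CCO[Si](C)(C)C(C)(C)C | intermediate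
21 | 2-chloro-N-methoxy-N-methylacetamide | CON(C)C(=O)CCl | starting material
22 | (4-methoxyphenyl)methanol | COc1ccc(CO)cc1 | starting material
23 | N-methoxy-2-[(4-methoxybenzyl)oxy]-N-methylacetamide | CON(C)C(=O)COCc1ccc(OC)cc1 | intermediate
24 | tert-butyldiphenyl(prop-2-yn-1-yloxy)silane | C#CCO[Si](c1ccccc1)(c1ccccc1)C(C)(C)C | starting material
25 | 5-[(tert-butyldiphenylsilyl)oxy]-1-[(4-methoxybenzyl)oxy]pent-3-yn-2-one | COc1ccc(COCC(=O)C#CCO[Si](c2ccccc2)(c2ccccc2)C(C)(C)C)cc1 | intermediate
26 | (Z)-5-[(tert-butyldiphenylsilyl)oxy]-4-iodo-1-[(4-methoxybenzyl)oxy]pent-3-en-2-one | COc1ccc(COCC(=O)/C=C(\I)CO[Si](c2ccccc2)(c2ccccc2)C(C)(C)C)cc1 | intermediate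
27 | aldol adduct: 20 extended at C9 by C8H(OPMB)–C7(=O)–C6H=C5(I)–C16H2OTBDPS (5Z); 9-OH as in the target, 8-OPMB syn to it | I/C=C\[C@H](OC(C)=O)[C@@](C)(CO[Si](C)(C)C(C)(C)C)[C@@H]([C@H](O)[C@@H](OCc1ccc(OC)cc1)C(=O)/C=C(\I)CO[Si](c1ccccc1)(c1ccccc1)C(C)(C)C)C(=C)CCO[Si](C)(C)C(C)(C)C | intermediate
28 | 9-O-acetate of 27 | I/C=C\[C@H](OC(C)=O)[C@@](C)(CO[Si](C)(C)C(C)(C)C)[C@@H]([C@H](OC(C)=O)[C@@H](OCc1ccc(OC)cc1)C(=O)/C=C(\I)CO[Si](c1ccccc1)(c1ccccc1)C(C)(C)C)C(=C)CCO[Si](C)(C)C(C)(C)C | intermediate
29 | C7 alcohol of 28 (C7 as in the target; 7,8-anti) | I/C=C\[C@H](OC(C)=O)[C@@](C)(CO[Si](C)(C)C(C)(C)C)[C@@H]([C@H](OC(C)=O)[C@@H](OCc1ccc(OC)cc1)[C@@H](O)/C=C(\I)CO[Si](c1ccccc1)(c1ccccc1)C(C)(C)C)C(=C)CCO[Si](C)(C)C(C)(C)C | intermediate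
30 | 2-bromopropanoyl bromide (racemic) | CC(Br)C(Br)=O | starting material
31 | 7-O-(2-bromopropanoyl) ester of 29 (both bromide epimers) | I/C=C\[C@H](OC(C)=O)[C@@](C)(CO[Si](C)(C)C(C)(C)C)[C@@H]([C@H](OC(C)=O)[C@@H](OCc1ccc(OC)cc1)[C@@H](OC(=O)C(C)Br)/C=C(\I)CO[Si](c1ccccc1)(c1ccccc1)C(C)(C)C)C(=C)CCO[Si](C)(C)C(C)(C)C | intermediate
32 | C8 alcohol: 31 without the PMB group | I/C=C\[C@H](OC(C)=O)[C@@](C)(CO[Si](C)(C)C(C)(C)C)[C@@H]([C@H](OC(C)=O)[C@@H](O)[C@@H](OC(=O)C(C)Br)/C=C(\I)CO[Si](c1ccccc1)(c1ccccc1)C(C)(C)C)C(=C)CCO[Si](C)(C)C(C)(C)C | intermediate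
33 | C8 ketone of 32 | I/C=C\[C@H](OC(C)=O)[C@@](C)(CO[Si](C)(C)C(C)(C)C)[C@@H]([C@H](OC(C)=O)C(=O)[C@@H](OC(=O)C(C)Br)/C=C(\I)CO[Si](c1ccccc1)(c1ccccc1)C(C)(C)C)C(=C)CCO[Si](C)(C)C(C)(C)C | intermediate
34 | hydroxy lactone: γ-lactone O7–C19(=O)–C17H(CH3)–C8(OH) closed on 33; C7, C8, C17 as in the target; (3Z)-C4 and (5Z)-C5 vinyl iodides | I/C=C\[C@H](OC(C)=O)[C@@](C)(CO[Si](C)(C)C(C)(C)C)[C@@H]([C@H](OC(C)=O)[C@@]3(O)[C@H](/C=C(\I)CO[Si](c1ccccc1)(c1ccccc1)C(C)(C)C)OC(=O)[C@@H]3C)C(=C)CCO[Si](C)(C)C(C)(C)C | intermediate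
35 | C4 trimethylstannane: 34 with SnMe3 in place of the C4 iodine | C[Sn](C)(C)/C=C\[C@H](OC(C)=O)[C@@](C)(CO[Si](C)(C)C(C)(C)C)[C@@H]([C@H](OC(C)=O)[C@@]3(O)[C@H](/C=C(\I)CO[Si](c1ccccc1)(c1ccccc1)C(C)(C)C)OC(=O)[C@@H]3C)C(=C)CCO[Si](C)(C)C(C)(C)C | intermediate
36 | ten-membered carbocycle C1–C10 with (3Z,5E)-diene and fused γ-lactone; 2,9-di-O-acetyl, 8-OH, 13,14-di-O-TBS, 16-O-TBDPS, 11(20)-methylene | CC(C)(C)[Si](C)(C)OCCC(=C)[C@@H]2[C@H](OC(C)=O)[C@@]3(O)[C@H](/C=C(CO[Si](c1ccccc1)(c1ccccc1)C(C)(C)C)\C=C/[C@H](OC(C)=O)[C@@]2(C)CO[Si](C)(C)C(C)(C)C)OC(=O)[C@@H]3C | intermediate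
37 | 13,14-diol of 36 | OCCC(=C)[C@@H]2[C@H](OC(C)=O)[C@@]3(O)[C@H](/C=C(CO[Si](c1ccccc1)(c1ccccc1)C(C)(C)C)\C=C/[C@H](OC(C)=O)[C@@]2(C)CO)OC(=O)[C@@H]3C | intermediate
38 | 13,14-dialdehyde (C14 formyl on C1; 4-oxobut-1-en-2-yl on C10) | O=CCC(=C)[C@@H]2[C@H](OC(C)=O)[C@@]3(O)[C@H](/C=C(CO[Si](c1ccccc1)(c1ccccc1)C(C)(C)C)\C=C/[C@H](OC(C)=O)[C@@]2(C)C=O)OC(=O)[C@@H]3C | intermediate
39 | 13,14-cis-diol with the six-membered ring closed; all centres except C11 as in the target; 11(20)-methylene; 16-O-TBDPS | O[C@H]1CC(=C)[C@@H]2[C@H](OC(C)=O)[C@@]3(O)[C@H](/C=C(CO[Si](c4ccccc4)(c4ccccc4)C(C)(C)C)\C=C/[C@H](OC(C)=O)[C@@]2(C)[C@H]1O)OC(=O)[C@@H]3C | intermediate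
40 | 2,9,13,14-tetraacetate of 39 | CC(=O)O[C@H]1CC(=C)[C@@H]2[C@H](OC(C)=O)[C@@]3(O)[C@H](/C=C(CO[Si](c4ccccc4)(c4ccccc4)C(C)(C)C)\C=C/[C@H](OC(C)=O)[C@@]2(C)[C@H]1OC(C)=O)OC(=O)[C@@H]3C | intermediate
41 | 16-O-TBDPS ether of the target (11R epoxide) | CC(=O)O[C@H]1C[C@]2(CO2)[C@@H]2[C@H](OC(C)=O)[C@@]3(O)[C@H](/C=C(CO[Si](c4ccccc4)(c4ccccc4)C(C)(C)C)\C=C/[C@H](OC(C)=O)[C@@]2(C)[C@H]1OC(C)=O)OC(=O)[C@@H]3C | intermediate
42 | CNP0317528.1 | CC(=O)O[C@H]1C[C@]2(CO2)[C@@H]2[C@H](OC(C)=O)[C@@]3(O)[C@H](/C=C(CO)\C=C/[C@H](OC(C)=O)[C@@]2(C)[C@H]1OC(C)=O)OC(=O)[C@@H]3C | target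

Total step count: 31.
Longest linear sequence: 25 steps (steps 4–14 and 18–31 from 6 and 7; the branch from 1 and 2 through steps 1–3, 7–14 and 18–31 is equally long).

The three steps most likely to fail

Step 25 (ring closure of the ten-membered diene). Intermolecular coupling of the stannylated intermediate (oligomerisation), or ionisation of the allylic acetate and allylic lactone by zerovalent palladium at 90 °C, may outrun closure of the strained ring. The fallback sets out from 34 and separates the two events. A Miyaura borylation with one equivalent of B2pin2 (Pd(dppf)Cl2, KOAc, DMSO, 50 °C) should take the less hindered disubstituted iodide and give the C4 pinacolboronate F1. A separate intramolecular Suzuki–Miyaura coupling with the C5 iodide at room temperature (Pd(PPh3)4, K3PO4, THF/H2O, 1 mM) then comes back to the route at 36.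

Step 28 (key step). Reduction may stop at hydroxy aldehydes, give the trans-diol or intermolecular pinacols, or the C13 aldehyde may conjugate or be trapped as a lactol by the C8 hydroxyl before coupling. The fallback sets out from 38. Non-basic double methylenation (Zn, CH2I2, TiCl4, THF, 0 °C) gives the 13,14-bis(vinyl) compound F2. Ring-closing metathesis (second-generation Grubbs catalyst, CH2Cl2, 40 °C) closes the six-membered ring as the C13=C14 cyclohexene F3; the exocyclic methylene can only give three- or four-membered rings and should stay out. Upjohn dihydroxylation with one equivalent of oxidant (OsO4 cat., NMO, acetone/H2O, 0 °C) on the α-face, anti to the axial C15 methyl, then comes back to the route at 39.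

Step 18 (aldol union). Facial selection at C9 may be poor because Felkin and anti-Felkin modes compete, and C10 of the α-branched aldehyde may epimerise during the reaction. The fallback sets out from 20 and puts C9 under reagent control. An Evans syn-glycolate aldol with (R)-4-benzyl-3-{[(4-methoxybenzyl)oxy]acetyl}-1,3-oxazolidin-2-one (Bu2BOTf, Et3N, CH2Cl2, −78 °C) gives the glycolate imide adduct F4. Transamination (AlMe3, MeNH(OMe)·HCl, CH2Cl2, −20 °C) gives the Weinreb amide F5. Addition of lithiated 24 (n-BuLi, THF, −78 °C, 2.2 equiv) gives the β-hydroxy ynone F6. Hydroiodination (NaI, AcOH, rt) as in step 17 then comes back to the route at 27.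

Further compounds

F1 | step 25 | C4 pinacolboronate: 34 with the pinacolatoboryl group in place of the C4 iodine (3Z; C5 iodide kept) | CC1(C)OB(/C=C\[C@H](OC(C)=O)[C@@](C)(CO[Si](C)(C)C(C)(C)C)[C@@H]([C@H](OC(C)=O)[C@@]3(O)[C@H](/C=C(\I)CO[Si](c2ccccc2)(c2ccccc2)C(C)(C)C)OC(=O)[C@@H]3C)C(=C)CCO[Si](C)(C)C(C)(C)C)OC1(C)C
F2 | step 28 | 13,14-bis(vinyl) compound: 38 with CH=CH2 in place of each CHO | C=CCC(=C)[C@@H]2[C@H](OC(C)=O)[C@@]3(O)[C@H](/C=C(CO[Si](c1ccccc1)(c1ccccc1)C(C)(C)C)\C=C/[C@H](OC(C)=O)[C@@]2(C)C=C)OC(=O)[C@@H]3C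
F3 | step 28 | C13=C14 cyclohexene with the six-membered ring closed (11(20)-methylene, 16-O-TBDPS) | C1CC(=C)[C@@H]2[C@H](OC(C)=O)[C@@]3(O)[C@H](/C=C(CO[Si](c4ccccc4)(c4ccccc4)C(C)(C)C)\C=C/[C@H](OC(C)=O)[C@@]2(C)C=1)OC(=O)[C@@H]3C
F4 | step 18 | glycolate imide adduct: 20 extended at C9 by C8H(OPMB)–C7(=O)–N-oxazolidinone; 9-OH as in the target, 8-OPMB syn | I/C=C\[C@H](OC(C)=O)[C@@](C)(CO[Si](C)(C)C(C)(C)C)[C@@H]([C@H](O)[C@@H](OCc1ccc(OC)cc1)C(=O)N1[C@H](Cc2ccccc2)COC1=O)C(=C)CCO[Si](C)(C)C(C)(C)C
F5 | step 18 | Weinreb amide: F4 with N(OMe)Me in place of the oxazolidinone | I/C=C\[C@H](OC(C)=O)[C@@](C)(CO[Si](C)(C)C(C)(C)C)[C@@H]([C@H](O)[C@@H](OCc1ccc(OC)cc1)C(=O)N(C)OC)C(=C)CCO[Si](C)(C)C(C)(C)C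
F6 | step 18 | β-hydroxy ynone: C7 ketone bearing C6≡C5–C16H2OTBDPS | I/C=C\[C@H](OC(C)=O)[C@@](C)(CO[Si](C)(C)C(C)(C)C)[C@@H]([C@H](O)[C@@H](OCc1ccc(OC)cc1)C(=O)C#CCO[Si](c1ccccc1)(c1ccccc1)C(C)(C)C)C(=C)CCO[Si](C)(C)C(C)(C)C
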